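The runs were computed for an exercise, and the scatter is random.

Can I charge 0.063 M of electrophile on the present recipe and leave it for 25 h, or must I add nucleophile first?

| setting | Saturday's | Thursday's | flask |
|---|---|---|---|
| electrophile | 0.032 M | 0.047 M | 0.063 M |
| nucleophile | 0.0693 M | 0.0693 M | 0.0693 M |
| free base | 0.0756 M | 0.0756 M | 0.0756 M |
| protic impurity | 0.0189 M | 0.0189 M | 0.0189 M |
| remark | run made earlier | run made earlier |  |
| time |  |  | 25 h |

| run | time / h | electrophile / % | target / % |
|---|---|---|---|
| Saturday's | 5.00 | 0 | 66 |
| Saturday's | 10.0 | 2 | 59 |
| Saturday's | 15.0 | 0 | 55 |
| Saturday's | 20.0 | 0 | 47 |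
| Thursday's | 5.00 | 5 | 65 |
| Thursday's | 10.0 | 1 | 63 |
| Thursday's | 15.0 | 5 | 61 |
| Thursday's | 20.0 | 0 | 56 |

(standard deviation of a reading: 1.5 percentage points)

* part of the electrophile that has reacted at 25 h
* share of the unused nucleophile that is free and not bound as protonated nucleophile, at 25 h

- the earlier runs do not show how much of nucleophile is bound; that part of a forecast is a guess

At 5.00 h, Saturday's run has 0.0109 M of its electrophile in neither electrophile nor target, and Thursday's has 0.0141 M. Both are readings, and both lie below the 0.0189 M of protic impurity, so I guess that the impurity takes electrophile as the nucleophile does.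

I therefore carry one quantity, the takers' margin: 0.0252 M for this flask, which is [nucleophile] plus [protic impurity] minus [electrophile], each at its charge. On this recipe the margin crosses zero at 0.0882 M of electrophile. Below that crossing I expect electrophile to be the limiting reagent, and above it I expect the takers to end first.

The margin in this flask is smaller than Thursday's 0.0412 M, but it is still positive. The last readings of electrophile in the two runs are 0% and 0%. So I add no nucleophile, and I expect electrophile to end within the scatter of zero.

The forecast gives 93% reacted and 45% of the unused nucleophile free, on the ground that “Acid balance is key”, so it stops short of where I expect the electrophile to end.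

    electrophile + nucleophile → acid set free + target (k = 22.0 M⁻¹ h⁻¹)
    nucleophile + acid set free ⇌ protonated nucleophile, settled at all times (K = 75000 M⁻¹)
    acid set free + free base ⇌ salt of the base, settled at all times (K = 5400 M⁻¹)
    nucleophile + target → over-reaction product (k = 1.40 M⁻¹ h⁻¹)
    electrophile + target → side product (k = 1.00 M⁻¹ h⁻¹)
    electrophile + protic impurity → quenched substrate (k = 13.0 M⁻¹ h⁻¹)

This flask reaches 99.5% reacted with 12.5% of the unused nucleophile free. With the margin at 0.0252 M, electrophile is first to run out, at 0.493% of its charge, while free base stands at 66% of its own. The neighbouring flask with 0.11 M of electrophile, other charges unchanged, falls short of takers by 0.0218 M. At 25 h it has 89.5% reacted, with electrophile at 10.5%, free nucleophile at 0.653% of its charge and 0.0100 M bound as protonated nucleophile; side product, counted as holding two, holds the most of the electrophile at 41.4%.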